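**Retrosynthetic overview**

1. Target 14 ⇐ pentabenzyl flavan 13 (global O-debenzylation). 13 ⇐ phenol-alcohol 12 by invertive O1–C2 closure; the pyran ring is the only ring formed and is made last.
2. 12 ⇐ keto-phenol 11 by catalyst-controlled ketone reduction (sets C2).
3. 11 ⇐ boron homoenolate 9 (β-boryl ketone, nucleophilic at the β-carbon) + hindered aryl bromide 4: stereospecific C4–aryl cross-coupling (sets C4).
4. 9 ⇐ chalcone 8 by enantioselective conjugate borylation; 8 ⇐ aldehyde 6 + acetophenone 7.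
5. 4 ⇐ 1 + 2 by acylation, then bromination; ring A, ring B and the phloroglucinol ring are bought as intact arenes.

The target is the (2S,4R), 2,4-trans flavan.

Assumption: 1,3,5-tris(benzyloxy)benzene and 9-phenylnonanoic acid are bought as catalogue compounds.

**Route**

Step 1
Reactants: 1 1,3,5-tris(benzyloxy)benzene; 2 9-phenylnonanoic acid
Product: 3 9-phenyl-1-[2,4,6-tris(benzyloxy)phenyl]nonan-1-one
Conditions: (CF3CO)2O (2.5 equiv), CH2Cl2, 0 °C to rt (acid and anhydride premixed, then 1)
Reagents that add atoms: none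
Why: Friedel–Crafts acylation through the mixed trifluoroacetic anhydride; the phloroglucinol triether is nucleophilic enough to need no Lewis acid, which spares the benzyl ethers, and the first acyl group deactivates the ring against a second.

Step 2
Reactants: 3 9-phenyl-1-[2,4,6-tris(benzyloxy)phenyl]nonan-1-one
Product: 4 1-[3-bromo-2,4,6-tris(benzyloxy)phenyl]-9-phenylnonan-1-one
Conditions: NBS (1.0 equiv), MeCN, 0 °C, dark
Reagents that add atoms: N-bromosuccinimide, O=C1CCC(=O)N1Br
Why: Electrophilic aromatic bromination; the two free ring positions are equivalent and each is activated by three alkoxy groups, so one equivalent gives the monobromide.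

Step 3
Reactants: 5 4-(benzyloxy)-2-hydroxybenzaldehyde
Product: 6 4-(benzyloxy)-2-(methoxymethoxy)benzaldehyde
Conditions: MOMCl, K2CO3, acetone, 0 °C to rt
Reagents that add atoms: chloromethyl methyl ether, COCCl
Why: Williamson-type O-alkylation; the MOM acetal masks the future O1 phenol through the basic and organometallic steps and is the only acid-labile group in the route.

Step 4
Reactants: 6 4-(benzyloxy)-2-(methoxymethoxy)benzaldehyde; 7 1-[4-(benzyloxy)phenyl]ethan-1-one
Product: 8 (E)-1-[4-(benzyloxy)phenyl]-3-[4-(benzyloxy)-2-(methoxymethoxy)phenyl]prop-2-en-1-one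
Conditions: KOH, EtOH/THF, rt
Reagents that add atoms: none
Why: Claisen–Schmidt aldol condensation of a methyl ketone with a non-enolisable aldehyde; dehydration gives the E-chalcone, which carries the whole C2–C3–C4 chain.

Step 5
Reactants: 8 (E)-1-[4-(benzyloxy)phenyl]-3-[4-(benzyloxy)-2-(methoxymethoxy)phenyl]prop-2-en-1-one
Product: 9 (S)-1-[4-(benzyloxy)phenyl]-3-[4-(benzyloxy)-2-(methoxymethoxy)phenyl]-3-(4,4,5,5-tetramethyl-1,3,2-dioxaborolan-2-yl)propan-1-one
Conditions: CuCl (5 mol %), NaOtBu (10 mol %), (R)-1-[(Sp)-2-(diphenylphosphino)ferrocenyl]ethyldicyclohexylphosphine (5.5 mol %), B2pin2 (1.1 equiv), MeOH (2 equiv), THF, rt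
Reagents that add atoms: bis(pinacolato)diboron, CC1(C)OB(OC1(C)C)B1OC(C)(C)C(C)(C)O1
Why: Copper-catalysed enantioselective conjugate borylation: the chiral phosphine–copper boryl adds boron to one face of the enone β-carbon and methanol protonates the copper enolate, which sets the benzylic C–B centre (future C4) as S and turns the normally electrophilic β-carbon into a boron homoenolate; the sense I expect from this ligand is S from memory of related cinnamate and enone cases, so it is checked by oxidation to the β-hydroxy ketone and the mirror-image ligand is used if it is opposite.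

Step 6
Reactants: 9 (S)-β-boryl ketone; 4 1-[3-bromo-2,4,6-tris(benzyloxy)phenyl]-9-phenylnonan-1-one
Product: 11 (R)-1-[4-(benzyloxy)phenyl]-3-[4-(benzyloxy)-2-hydroxyphenyl]-3-[2,4,6-tris(benzyloxy)-3-(9-phenylnonanoyl)phenyl]propan-1-one, via MOM-protected (R)-triaryl ketone 10 (not isolated)
Conditions: Pd(OAc)2 (10 mol %), XPhos (20 mol %), K2CO3 (3 equiv), toluene/H2O (10:1), 90 °C; then MeOH, 6 M HCl (excess), 45 °C
Reagents that add atoms: none
Why: Proposed new method: Suzuki–Miyaura coupling in which boronate 9 acts as a homoenolate, so that the enone β-carbon and the aryl bromide carbon (both electrophiles by nature) are joined; the ketone oxygen can coordinate boron in a five-membered chelate, which should enforce backside (invertive, open SE2) transmetalation to the arylpalladium bromide (divalent palladium) formed from 4 and XPhos-ligated zerovalent palladium, and the resulting C,O-chelated palladium homoenolate should resist β-hydride elimination until reductive elimination gives the (R)-triarylmethine (future C4), after which acid in the same flask cleaves only the MOM acetal; the closest known reactions are the invertive couplings of secondary β-trifluoroborato amides, 3,3-diboryl esters and α-(acylamino)benzyl boronates and the coupling of secondary alkylboron reagents with di-ortho-substituted aryl bromides under bulky phosphines; if the coupling proves retentive, the mirror-image ligand in step 5 restores the (R) centre.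

Step 7
Reactants: 11 (R)-keto-phenol
Product: 12 (1R,3R)-1-[4-(benzyloxy)phenyl]-3-[4-(benzyloxy)-2-hydroxyphenyl]-3-[2,4,6-tris(benzyloxy)-3-(9-phenylnonanoyl)phenyl]propan-1-ol
Conditions: RuCl[(R,R)-TsDPEN](p-cymene) (2 mol %), HCO2H (3 equiv), Et3N (15 equiv), DMF, 40 °C
Reagents that add atoms: none
Why: Noyori asymmetric transfer hydrogenation: the catalyst reads the aryl/alkyl pair of the unhindered 4-benzyloxyphenyl ketone and gives the (1R) carbinol under catalyst control (the C3 centre is remote), while the di-ortho-benzyloxy aryl ketone cannot reach the required transition state and is left alone; the amine-rich medium avoids acid-induced ionisation of the keto-phenol.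

Step 8
Reactants: 12 (1R,3R)-phenol-alcohol
Product: 13 1-{2,4,6-tris(benzyloxy)-3-[(2S,4R)-7-(benzyloxy)-2-[4-(benzyloxy)phenyl]chroman-4-yl]phenyl}-9-phenylnonan-1-one
Conditions: PPh3, DIAD, THF, 0 °C
Reagents that add atoms: none
Why: Intramolecular Mitsunobu etherification: the only free phenol displaces the benzylic oxyphosphonium in a six-membered SN2 closure with inversion, turning (1R) into (2S) and giving the 2,4-trans flavan with C4 untouched.

Step 9
Reactants: 13 pentabenzyl (2S,4R)-flavan
Product: 14 (+)-myristinin D, 1-{2,4,6-trihydroxy-3-[(2S,4R)-7-hydroxy-2-(4-hydroxyphenyl)chroman-4-yl]phenyl}-9-phenylnonan-1-one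
Conditions: H2 (1 atm), Pd(OH)2/C, EtOAc/MeOH, rt
Reagents that add atoms: none
Why: Hydrogenolysis of the five aryl benzyl ethers; the hindered acylphloroglucinol ketone and the cyclic benzylic C2–O bond are expected to survive these mild conditions, and neither stereocentre is touched.

**Compound list**

1 | 1,3,5-tris(benzyloxy)benzene | c1c(OCc2ccccc2)cc(OCc2ccccc2)cc1OCc1ccccc1 | starting material
2 | 9-phenylnonanoic acid | OC(=O)CCCCCCCCc1ccccc1 | starting material
3 | 9-phenyl-1-[2,4,6-tris(benzyloxy)phenyl]nonan-1-one | O=C(CCCCCCCCc1ccccc1)c1c(OCc2ccccc2)cc(OCc2ccccc2)cc1OCc1ccccc1 | intermediate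
4 | 1-[3-bromo-2,4,6-tris(benzyloxy)phenyl]-9-phenylnonan-1-one | O=C(CCCCCCCCc1ccccc1)c1c(OCc2ccccc2)cc(OCc2ccccc2)c(Br)c1OCc1ccccc1 | intermediate
5 | 4-(benzyloxy)-2-hydroxybenzaldehyde | O=Cc1ccc(OCc2ccccc2)cc1O | starting material
6 | 4-(benzyloxy)-2-(methoxymethoxy)benzaldehyde | O=Cc1ccc(OCc2ccccc2)cc1OCOC | intermediate
7 | 1-[4-(benzyloxy)phenyl]ethan-1-one | CC(=O)c1ccc(OCc2ccccc2)cc1 | starting material
8 | (E)-1-[4-(benzyloxy)phenyl]-3-[4-(benzyloxy)-2-(methoxymethoxy)phenyl]prop-2-en-1-one | O=C(/C=C/c1ccc(OCc2ccccc2)cc1OCOC)c1ccc(OCc2ccccc2)cc1 | intermediate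
9 | (S)-1-[4-(benzyloxy)phenyl]-3-[4-(benzyloxy)-2-(methoxymethoxy)phenyl]-3-(4,4,5,5-tetramethyl-1,3,2-dioxaborolan-2-yl)propan-1-one | O=C(C[C@H](B1OC(C)(C)C(C)(C)O1)c1ccc(OCc2ccccc2)cc1OCOC)c1ccc(OCc2ccccc2)cc1 | intermediate
10 | (R)-1-[4-(benzyloxy)phenyl]-3-[4-(benzyloxy)-2-(methoxymethoxy)phenyl]-3-[2,4,6-tris(benzyloxy)-3-(9-phenylnonanoyl)phenyl]propan-1-one | O=C(C[C@H](c1ccc(OCc2ccccc2)cc1OCOC)c1c(OCc2ccccc2)cc(OCc2ccccc2)c(C(=O)CCCCCCCCc2ccccc2)c1OCc1ccccc1)c1ccc(OCc2ccccc2)cc1 | intermediate (not isolated)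
11 | (R)-1-[4-(benzyloxy)phenyl]-3-[4-(benzyloxy)-2-hydroxyphenyl]-3-[2,4,6-tris(benzyloxy)-3-(9-phenylnonanoyl)phenyl]propan-1-one | O=C(C[C@H](c1ccc(OCc2ccccc2)cc1O)c1c(OCc2ccccc2)cc(OCc2ccccc2)c(C(=O)CCCCCCCCc2ccccc2)c1OCc1ccccc1)c1ccc(OCc2ccccc2)cc1 | intermediate
12 | (1R,3R)-1-[4-(benzyloxy)phenyl]-3-[4-(benzyloxy)-2-hydroxyphenyl]-3-[2,4,6-tris(benzyloxy)-3-(9-phenylnonanoyl)phenyl]propan-1-ol | O[C@@H](c1ccc(OCc2ccccc2)cc1)C[C@H](c1ccc(OCc2ccccc2)cc1O)c1c(OCc2ccccc2)cc(OCc2ccccc2)c(C(=O)CCCCCCCCc2ccccc2)c1OCc1ccccc1 | intermediate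
13 | 1-{2,4,6-tris(benzyloxy)-3-[(2S,4R)-7-(benzyloxy)-2-[4-(benzyloxy)phenyl]chroman-4-yl]phenyl}-9-phenylnonan-1-one | O=C(CCCCCCCCc1ccccc1)c1c(OCc2ccccc2)cc(OCc2ccccc2)c([C@@H]2C[C@@H](c3ccc(OCc4ccccc4)cc3)Oc3cc(OCc4ccccc4)ccc32)c1OCc1ccccc1 | intermediate
14 | (+)-myristinin D | O=C(CCCCCCCCc1ccccc1)c1c(O)cc(O)c([C@@H]2C[C@@H](c3ccc(O)cc3)Oc3cc(O)ccc32)c1O | target

**Step count and risks**

Total step count: 9. Longest linear sequence: 7 steps (5 → 6 → 8 → 9 → 11 → 12 → 13 → 14). The aryl bromide branch (1 → 3 → 4) is 2 steps and joins at step 6.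

Steps most likely to fail:

Step 6 (stereospecific homoenolate coupling). The two-electron transmetalation of a secondary benzylic boronate onto a di-ortho-substituted arylpalladium species may be too slow, leaving protodeboronation or return to chalcone 8. The fallback sets out from boronate 9 and bromide 4 and changes to single-electron transmetalation. 9 is converted with KHF2 (MeOH/H2O) into potassium (S)-trifluoroborate F1. F1 is coupled with 4 under [Ir{dF(CF3)ppy}2(bpy)]PF6, NiCl2(dme), 4,4'-di-tert-butyl-2,2'-bipyridine and 2,6-lutidine in dioxane under blue light, where the β-keto benzylic radical is captured at nickel. The radical is planar, so the product is the racemic MOM ketone F2, and the same HCl/MeOH treatment gives the racemic keto-phenol F3. Step 7 on F3 gives 12 together with its (1R,3S) diastereomer F4, which is removed by chromatography; the route is rejoined at 12. The cost is at most half of the material, unless a chiral bis(oxazoline) ligand on nickel makes the radical capture enantioconvergent, and the hindered bromide may also be slow at nickel.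

Step 8 (Mitsunobu closure). The 4-benzyloxybenzylic oxyphosphonium can ionise, giving styrene by elimination or loss of stereochemical fidelity at C2.

Step 7 (transfer hydrogenation). The electron-rich, β-branched ketone may reduce slowly or with incomplete catalyst control. The fallback sets out from 11 and gives up catalyst control for separation and recycling: NaBH4 in THF/MeOH at −20 °C reduces only the unhindered ketone and gives 12 plus its (1S,3R) epimer F5. The two are separated by chromatography and F5 is returned to 11 with MnO2 in CH2Cl2; the route is rejoined at 12.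

**Further compounds**

F1 | step 6 | potassium (S)-{3-[4-(benzyloxy)phenyl]-1-[4-(benzyloxy)-2-(methoxymethoxy)phenyl]-3-oxopropyl}trifluoroborate | O=C(C[C@H]([B-](F)(F)F)c1ccc(OCc2ccccc2)cc1OCOC)c1ccc(OCc2ccccc2)cc1.[K+]
F2 | step 6 | racemic 1-[4-(benzyloxy)phenyl]-3-[4-(benzyloxy)-2-(methoxymethoxy)phenyl]-3-[2,4,6-tris(benzyloxy)-3-(9-phenylnonanoyl)phenyl]propan-1-one | O=C(CC(c1ccc(OCc2ccccc2)cc1OCOC)c1c(OCc2ccccc2)cc(OCc2ccccc2)c(C(=O)CCCCCCCCc2ccccc2)c1OCc1ccccc1)c1ccc(OCc2ccccc2)cc1
F3 | step 6 | racemic 1-[4-(benzyloxy)phenyl]-3-[4-(benzyloxy)-2-hydroxyphenyl]-3-[2,4,6-tris(benzyloxy)-3-(9-phenylnonanoyl)phenyl]propan-1-one | O=C(CC(c1ccc(OCc2ccccc2)cc1O)c1c(OCc2ccccc2)cc(OCc2ccccc2)c(C(=O)CCCCCCCCc2ccccc2)c1OCc1ccccc1)c1ccc(OCc2ccccc2)cc1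
F4 | step 6 | (1R,3S)-1-[4-(benzyloxy)phenyl]-3-[4-(benzyloxy)-2-hydroxyphenyl]-3-[2,4,6-tris(benzyloxy)-3-(9-phenylnonanoyl)phenyl]propan-1-ol | O[C@@H](c1ccc(OCc2ccccc2)cc1)C[C@@H](c1ccc(OCc2ccccc2)cc1O)c1c(OCc2ccccc2)cc(OCc2ccccc2)c(C(=O)CCCCCCCCc2ccccc2)c1OCc1ccccc1
F5 | step 7 | (1S,3R)-1-[4-(benzyloxy)phenyl]-3-[4-(benzyloxy)-2-hydroxyphenyl]-3-[2,4,6-tris(benzyloxy)-3-(9-phenylnonanoyl)phenyl]propan-1-ol | O[C@H](c1ccc(OCc2ccccc2)cc1)C[C@H](c1ccc(OCc2ccccc2)cc1O)c1c(OCc2ccccc2)cc(OCc2ccccc2)c(C(=O)CCCCCCCCc2ccccc2)c1OCc1ccccc1
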